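Remark on the chemistry: the C3 lactol carbon equilibrates in solution with the ring-opened, achiral 2-formylbenzoic acid, so the (3R) compound is taken to be the crystalline solid, and it is assumed that the racemate crystallises as a conglomerate. Ring B is numbered as in phthalide (C1 carbonyl, O2, C3 lactol carbon, C3a, C4 to C7, C7a).

## Structural features

The target is a benzyl-type depside. Ring A, a 2-hydroxy-4-methoxy-3,6-dimethylbenzoyl unit, is tied through an ester oxygen and one methylene carbon to C6 of ring B. Ring B is a 3-hydroxyphthalide, a five-membered lactol-lactone fused at C3a–C7a, with a methoxy group at C5, the acyloxymethyl arm at C6 and a free hydroxyl at C7; only C4 carries hydrogen. The single stereocentre is the lactol carbon C3. It has no stereogenic neighbour, and as a cyclic hemiacylal it opens reversibly, so its configuration does not hold in solution. Fragile points are this lactol (pseudo-esters with alcohols, aminals with amines), the benzylic ester whose methylene lies between two ring oxygens and can ionise towards an ortho-quinone methide, and two oxidisable phenols. The real difficulty is regiochemical: C3a, C7a, C7, C6 and C5 must receive a formyl-level carbon, a carboxyl carbon, an oxygen, a hydroxymethyl carbon and an oxygen in unbroken sequence. The key step uses the fact that C3 and C1 sit on the neighbouring atoms C3a and C7a directly beside the C7 oxygen. An aryne across C3a–C7a is polarised by that oxygen, so a carbon nucleophile enters at C3a and a carbon electrophile at C7a.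

## Logic of the disconnections

20 to 19: no bond is cut; only the configuration at C3 is at issue. Since C3 epimerises by ring opening, no solution-phase reagent can fix it. The problem is therefore reduced to making 19 and letting the crystal lattice select one hand. The forward step must couple fast epimerisation in solution with growth of (3R) crystals only.

19 to 18 to 17: the C3–O2 bond is cut, which opens the lactol to a formyl acid held as its allyl ester in 18; the C7 oxygen is masked in 17. The lactol closes by itself once the acid is free, so no ring-forming reagent is needed and the two carbonyl carbons become an ordinary aldehyde and ester. The demand is that the last unmasking be neutral and the acetal cleavage brief, because the benzylic ester is already present.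

17 to 13 and 16: the CH2–O bond of the benzylic ester is cut. This is the convergent cut between the two rings. The alkyl–oxygen bond is chosen because the carbonyl of 16 is flanked by two ortho substituents and is poorly accessible. The forward step must activate the alcohol of 13 without ionising it, which the formyl group para to the CH2 helps, and must leave the phenol of 16 untouched.

16 to 15 to 14: one O–CH3 bond and the ester C–O bond are cut. 14 is commercial and already holds every carbon of ring A. The forward steps must tell the two hydroxyls apart; the one hydrogen-bonded to the ester carbonyl is the unreactive one.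

13 to 12 to 11 to 10: only functional groups change (aldehyde from the dithiane, alcohol from the silyl ether, C–H from C–Si, allyl ester from the acid). 10 is what the key step delivers. The C–Si bond on the dithiane carbon must be broken before the dithiane is hydrolysed, or an acylsilane would result. One fluoride treatment removes both silicon groups.

10 to 5, 6 and 7 through 8 and 9: the C3a–C3 and C7a–C1 bonds are cut together. Both carbon substituents are removed in one operation, and ring B falls back to a fluoroarene with only two ring hydrogens. The forward step must deprotonate only C3a–H, add the carbanion only at C3a, and keep 9 alive until 7 arrives. For the last reason 6 carries SiMe3 at its C2. With hydrogen at that carbon the adduct would hold a benzylic C–H roughly ten pK units more acidic than an arene C–H right beside the aryllithium, and proton transfer would divert the carboxylation to the dithiane carbon. 6 is commercial.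

5 to 4 to 3 to 2 to 1: the C6–CH2 bond and two O-protecting bonds are cut. 1 is commercial and carries fluorine and both oxygens in the right places. The forward lithiation must go to the C–H between the two oxygens and not to the one beside fluorine; alkyllithium coordination to both oxygens secures this.

## Other disconnections considered

Alternative 1: the cut is the C7a–C3a bond of ring B itself. The benzene ring would be folded from the acyclic 6-(5,5-dimethoxy-2,4-dioxopentyl)-2,2-dimethyl-4H-1,3-dioxin-4-one A1. A mild base (Et3N or Cs2CO3) would form the dienolate, the dioxinone α-carbon would add to the ketone next to the acetal, and dehydration would give 5-(dimethoxymethyl)-7-hydroxy-2,2-dimethyl-4H-1,3-benzodioxin-4-one A2.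
- In favour: C1 and C3 arrive at the right oxidation levels and on adjacent carbons by construction. The two ring oxygens are differentiated from the outset (one free, one in the acetonide). No organolithium or cryogenic step is needed. On the C3a/C7a adjacency and on oxygen differentiation this plan is the equal of the chosen one or better.
- Against: A2 lacks the C6 carbon. A later hydroxymethylation would have to choose between two positions ortho to the free hydroxyl, and the wanted one lies between two oxygens, the more hindered site. A1 is a sensitive polycarbonyl compound that needs several steps itself.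
- Comparison: the chosen plan fixes the C6 carbon before the key step, by lithiation between two oxygens where there is no choice of site. Mechanistically the aldol folding is milder than aryne chemistry. In step count Alternative 1 is expected to be two to three steps longer because of A1 and the late C6 problem.

Alternative 2: the cuts are C3a–C3 and C3–O2. 2,4-Dimethoxy-3-methylbenzoic acid A3 would be heated with Pd(OAc)2 (divalent palladium), K2HPO4 and CH2Br2. Carboxylate-directed palladation of the one ortho C–H, alkylation and displacement of the second bromide by the carboxylate would give 5,7-dimethoxy-6-methylisobenzofuran-1(3H)-one A4.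
- In favour: A3 is cheap and has one ortho C–H, so site selectivity is as secure as in the chosen plan. The lactone ring closes in the same operation without protecting groups, which is better in atom and step economy up to that point.
- Against: C3 arrives as a methylene, one oxidation level too low, and C6 arrives as a methyl group. Two benzylic positions would then have to be oxidised to different levels, and a radical bromination would have to tell the lactone CH2 from the aryl CH3. The C7 methyl ether would need selective cleavage (plausible with BCl3 because of the neighbouring carbonyl). The conditions are hot, with CH2Br2 as solvent.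
- Comparison: the chosen plan delivers C3 at the aldehyde level and C6 already oxygenated, at the price of protecting groups and low-temperature organolithium work. Alternative 2 is shorter to the bicyclic core but leaves the harder selectivity problems for later.

Alternative 3: the cuts are C6–CH2 and CH2–O. Allyl 2-formyl-6-hydroxy-4-methoxybenzoate A5, CH2O and 16 would be joined in one pot with PhB(OH)2. The boron template would direct ortho-hydroxymethylation to allyl 7-formyl-5-methoxy-2-phenyl-4H-1,3,2-benzodioxaborine-8-carboxylate A7. Heating would release an ortho-quinone methide that 16 would trap as allyl 2-formyl-6-hydroxy-5-[(2-hydroxy-4-methoxy-3,6-dimethylbenzoyl)oxymethyl]-4-methoxybenzoate A6, which is identical with 18.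
- In favour: it is the most convergent union. It introduces the C6 carbon and the ester together, needs no benzylic alcohol protection, and the only free ortho position of A5 is the right one. In step count it is better than the chosen plan, since formylation, reduction, silylation, desilylation and the separate esterification would fall away.
- Against: it does not create the adjacent formyl, carboxyl and oxygen triad; A5 must already contain it. The arene of A5 is deactivated (formyl para and ester meta to the reacting carbon). The free aldehyde can compete for the boronic acid and CH2O. The quinone methide would have to be intercepted by a hindered acid whose addition is reversible.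
- Comparison: the two plans answer different questions and could be combined (aryne coupling for the triad, quinone methide union for the arm). The chosen plan keeps every bond formation of an established type on an electron-rich ring.

Key step: step 4

## Route

**Step 1**
Reactants: 1 2-fluoro-5-methoxyphenol
Product: 2 1-fluoro-4-methoxy-2-(methoxymethoxy)benzene
Conditions: CH2(OMe)2, AcCl, ZnBr2 (cat.), toluene, rt; then 1, i-Pr2NEt, 0 °C to rt; aq. NH4Cl
Reagents that add atoms: chloromethyl methyl ether, COCCl, formed in the flask from dimethoxymethane, COCOC
Why: O-alkylation of the phenol by the oxocarbenium-type chloride (Williamson-type etherification); making the chloride in solution avoids handling the neat carcinogen, and the acetal is the chelating director needed in steps 2 and 4.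

**Step 2**
Reactants: 2 1-fluoro-4-methoxy-2-(methoxymethoxy)benzene
Product: 4 [3-fluoro-6-methoxy-2-(methoxymethoxy)phenyl]methanol, via 3-fluoro-6-methoxy-2-(methoxymethoxy)benzaldehyde 3 (not isolated)
Conditions: n-BuLi, THF, −78 to −40 °C; DMF, −78 to 0 °C; then MeOH, NaBH4, 0 °C
Reagents that add atoms: N,N-dimethylformamide, CN(C)C=O
Why: Directed ortho-metalation; the alkyllithium is held by both oxygens and removes the C–H between them, and the resulting aryllithium is meta to fluorine so it cannot lose LiF. Formylation by DMF and borohydride reduction in the same flask give the benzylic alcohol.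

**Step 3**
Reactants: 4 [3-fluoro-6-methoxy-2-(methoxymethoxy)phenyl]methanol
Product: 5 tert-butyl{[3-fluoro-6-methoxy-2-(methoxymethoxy)phenyl]methoxy}dimethylsilane
Conditions: TBSCl, imidazole, DMF, rt
Reagents that add atoms: tert-butyl(chloro)dimethylsilane, CC(C)(C)[Si](C)(C)Cl
Why: Standard imidazole-promoted silylation of a primary alcohol; the bulky silyl ether removes the acidic O–H before the organolithium chemistry and tolerates amide bases at low temperature.

**Step 4**
Reactants: 5 tert-butyl{[3-fluoro-6-methoxy-2-(methoxymethoxy)phenyl]methoxy}dimethylsilane; 6 2-(trimethylsilyl)-1,3-dithiane; 7 carbon dioxide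
Product: 10 3-{[tert-butyl(dimethyl)silyl]oxymethyl}-4-methoxy-2-(methoxymethoxy)-6-[2-(trimethylsilyl)-1,3-dithian-2-yl]benzoic acid, via the C3a–C7a aryne 8 (not isolated), via the C7a aryllithium 9 (not isolated)
Conditions: 5, lithium 2,2,6,6-tetramethylpiperidide (1.2 equiv), THF, −78 °C; 2-lithio derivative of 6 (2.5 equiv, from 6 and n-BuLi, THF, −30 °C), −78 to −20 °C; CO2 (dried gas), −78 °C to rt; cold 0.5 M HCl to pH 4
Reagents that add atoms: none
Why: The amide base removes C3a–H, the only hydrogen ortho to fluorine and the most acidic ring hydrogen (an alkyllithium would instead be drawn to C4–H by the C5 methoxy group), and on warming LiF is lost to give aryne 8. The silyl-substituted dithianyl carbanion adds at C3a, the aryne carbon remote from the C7 methoxymethoxy group, because the charge developing at C7a is stabilised inductively by the adjacent C–O bond and by chelation of lithium to the acetal oxygens; this gives aryllithium 9. The dithiane carbon in 9 is quaternary (aryl, SiMe3, two sulfurs), so no acidic C–H is present that could protonate C7a, which is the reason for using 6 and not the parent heterocycle. CO2 then carboxylates C7a, so the C3a–C3 and C7a–C1 bonds are both made in one flask. The closest known reaction type is the three-component coupling of a 3-alkoxybenzyne, generated from a haloarene with base, with an organolithium followed by electrophilic quench of the ortho-alkoxy aryllithium. No ring is closed and no stereocentre is formed. The step needs three selectivities: the site of deprotonation (secured by the single C–H ortho to fluorine), the direction of addition (secured by the C7 oxygen) and the survival of 9 until the quench (secured by the blocked dithiane carbon and low temperature).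

**Step 5**
Reactants: 10 3-{[tert-butyl(dimethyl)silyl]oxymethyl}-4-methoxy-2-(methoxymethoxy)-6-[2-(trimethylsilyl)-1,3-dithian-2-yl]benzoic acid
Product: 11 allyl 3-{[tert-butyl(dimethyl)silyl]oxymethyl}-4-methoxy-2-(methoxymethoxy)-6-[2-(trimethylsilyl)-1,3-dithian-2-yl]benzoate
Conditions: allyl bromide, K2CO3, DMF, rt
Reagents that add atoms: allyl bromide, C=CCBr
Why: SN2 alkylation at the carboxylate oxygen, which is indifferent to the two ortho substituents that would block attack at the carbonyl carbon; the allyl ester can later be removed under neutral conditions.

**Step 6**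
Reactants: 11 allyl 3-{[tert-butyl(dimethyl)silyl]oxymethyl}-4-methoxy-2-(methoxymethoxy)-6-[2-(trimethylsilyl)-1,3-dithian-2-yl]benzoate
Product: 12 allyl 6-(1,3-dithian-2-yl)-3-(hydroxymethyl)-4-methoxy-2-(methoxymethoxy)benzoate
Conditions: TBAF (3 equiv), THF, H2O (5 equiv), 0 °C to rt
Reagents that add atoms: none
Why: Fluoride cleaves the O–Si bond and also the C–Si bond, whose leaving carbanion is stabilised by two sulfurs and the aryl ring and is protonated by water (protodesilylation). It must precede step 7, because a dithiane still bearing silicon would hydrolyse to an acylsilane.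

**Step 7**
Reactants: 12 allyl 6-(1,3-dithian-2-yl)-3-(hydroxymethyl)-4-methoxy-2-(methoxymethoxy)benzoate
Product: 13 allyl 6-formyl-3-(hydroxymethyl)-4-methoxy-2-(methoxymethoxy)benzoate
Conditions: MeI, CaCO3, MeCN/H2O (9:1), 45 °C
Reagents that add atoms: water, O
Why: S-Methylation turns the thioacetal sulfurs into sulfonium leaving groups and water delivers the aldehyde (alkylative dithiane hydrolysis); CaCO3 buffers the HI so acetal and allyl ester survive. It is done here because 12 has no free phenol, and because the new formyl group para to the CH2OH makes the alcohol a cleaner SN2 substrate in step 10 and damps benzylic ionisation in step 11.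

**Step 8**
Reactants: 14 methyl 2,4-dihydroxy-3,6-dimethylbenzoate
Product: 15 methyl 2-hydroxy-4-methoxy-3,6-dimethylbenzoate
Conditions: MeI (1.1 equiv), K2CO3, acetone, 40 °C
Reagents that add atoms: iodomethane, CI
Why: Selective Williamson methylation of the C4 hydroxyl; the C2 hydroxyl is locked in a hydrogen bond to the ester carbonyl and flanked by a methyl group, so it is much less acidic and less nucleophilic.

**Step 9**
Reactants: 15 methyl 2-hydroxy-4-methoxy-3,6-dimethylbenzoate
Product: 16 2-hydroxy-4-methoxy-3,6-dimethylbenzoic acid
Conditions: KOH, DMSO/H2O, 80 °C; then cold 1 M HCl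
Reagents that add atoms: potassium hydroxide, [K+].[OH-]
Why: Saponification of a hindered salicylate, which needs poorly solvated hydroxide and heat; the product is stable as its dianion, and cold acidification avoids decarboxylation of the electron-rich acid.

**Step 10**
Reactants: 13 allyl 6-formyl-3-(hydroxymethyl)-4-methoxy-2-(methoxymethoxy)benzoate; 16 2-hydroxy-4-methoxy-3,6-dimethylbenzoic acid
Product: 17 allyl 6-formyl-3-[(2-hydroxy-4-methoxy-3,6-dimethylbenzoyl)oxymethyl]-4-methoxy-2-(methoxymethoxy)benzoate
Conditions: PPh3, diisopropyl azodicarboxylate, THF, 0 °C to rt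
Reagents that add atoms: none
Why: Mitsunobu esterification; the alcohol is activated as an alkoxyphosphonium ion and displaced by the carboxylate, so the hindrance around the acid carbonyl is irrelevant. The carboxylic acid is far more acidic than the hydrogen-bonded phenol and reacts selectively.

**Step 11**
Reactants: 17 allyl 6-formyl-3-[(2-hydroxy-4-methoxy-3,6-dimethylbenzoyl)oxymethyl]-4-methoxy-2-(methoxymethoxy)benzoate
Product: 18 allyl 2-formyl-6-hydroxy-5-[(2-hydroxy-4-methoxy-3,6-dimethylbenzoyl)oxymethyl]-4-methoxybenzoate
Conditions: CF3CO2H/CH2Cl2 (1:10), H2O (2 equiv), 0 °C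
Reagents that add atoms: none
Why: Acid-catalysed acetal hydrolysis; a phenolic methoxymethyl ether beside an ester carbonyl is among the most labile acetals, so cold dilute acid for a short time should suffice. The formyl group para and the ester meta to the benzylic carbon disfavour ionisation of the depside ester.

**Step 12**
Reactants: 18 allyl 2-formyl-6-hydroxy-5-[(2-hydroxy-4-methoxy-3,6-dimethylbenzoyl)oxymethyl]-4-methoxybenzoate
Product: 19 racemic [3,7-dihydroxy-5-methoxy-1-oxo-1,3-dihydroisobenzofuran-6-yl]methyl 2-hydroxy-4-methoxy-3,6-dimethylbenzoate
Conditions: Pd(PPh3)4 (5 mol %), TolSO2Na (1.2 equiv), THF/H2O (4:1), rt; then cold 0.5 M HCl to pH 3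
Reagents that add atoms: none
Why: Tsuji–Trost-type deallylation; zerovalent palladium ionises the allyl ester to a π-allyl complex that the sulfinate captures, a scavenger that does not condense with the aldehyde as an amine would. The freed 2-formylbenzoic acid closes spontaneously to the lactol (5-exo-trig addition of the carboxyl oxygen to the aldehyde), and C3 forms without control, as the racemate.

**Step 13**
Reactants: 19 racemic [3,7-dihydroxy-5-methoxy-1-oxo-1,3-dihydroisobenzofuran-6-yl]methyl 2-hydroxy-4-methoxy-3,6-dimethylbenzoate
Product: 20 [(3R)-3,7-dihydroxy-5-methoxy-1-oxo-1,3-dihydroisobenzofuran-6-yl]methyl 2-hydroxy-4-methoxy-3,6-dimethylbenzoate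
Conditions: slurry in EtOAc/heptane, Et3N (5 mol %), glass beads, seeds of 20 (from a milligram-scale separation of 19 on a chiral stationary phase), 20 °C; filter, dry cold
Reagents that add atoms: none
Why: Proposed new method: C3 epimerises in solution through the achiral ring-opened formyl acid (ring–chain tautomerism, base-catalysed), so a ground, stirred suspension seeded with (3R) crystals should funnel both enantiomers into the (3R) solid provided 19 forms a conglomerate; the configuration is set by the seed lattice and not by a reagent. The closest known reaction type is the attrition-enhanced deracemisation (crystallisation-induced asymmetric transformation) of conglomerate-forming 3-hydroxyisoindolin-1-ones that racemise by the same ring–chain equilibrium.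

## Compound list

1 | 2-fluoro-5-methoxyphenol | COc1ccc(F)c(O)c1 | starting material
2 | 1-fluoro-4-methoxy-2-(methoxymethoxy)benzene | COCOc1cc(OC)ccc1F | intermediate
3 | 3-fluoro-6-methoxy-2-(methoxymethoxy)benzaldehyde | COCOc1c(F)ccc(OC)c1C=O | intermediate (not isolated)
4 | [3-fluoro-6-methoxy-2-(methoxymethoxy)phenyl]methanol | COCOc1c(F)ccc(OC)c1CO | intermediate
5 | tert-butyl{[3-fluoro-6-methoxy-2-(methoxymethoxy)phenyl]methoxy}dimethylsilane | COCOc1c(F)ccc(OC)c1CO[Si](C)(C)C(C)(C)C | intermediate
6 | 2-(trimethylsilyl)-1,3-dithiane | C[Si](C)(C)C1SCCCS1 | starting material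
7 | carbon dioxide | O=C=O | starting material
8 | tert-butyl{[6-methoxy-2-(methoxymethoxy)-3,4-didehydrophenyl]methoxy}dimethylsilane (the C3a–C7a aryne) | COCOC1=C(CO[Si](C)(C)C(C)(C)C)C(OC)=CC#C1 | intermediate (not isolated)
9 | {3-{[tert-butyl(dimethyl)silyl]oxymethyl}-4-methoxy-2-(methoxymethoxy)-6-[2-(trimethylsilyl)-1,3-dithian-2-yl]phenyl}lithium (the C7a aryllithium) | [Li]c1c(OCOC)c(CO[Si](C)(C)C(C)(C)C)c(OC)cc1C1([Si](C)(C)C)SCCCS1 | intermediate (not isolated)
10 | 3-{[tert-butyl(dimethyl)silyl]oxymethyl}-4-methoxy-2-(methoxymethoxy)-6-[2-(trimethylsilyl)-1,3-dithian-2-yl]benzoic acid | COCOc1c(C(=O)O)c(C2([Si](C)(C)C)SCCCS2)cc(OC)c1CO[Si](C)(C)C(C)(C)C | intermediate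
11 | allyl 3-{[tert-butyl(dimethyl)silyl]oxymethyl}-4-methoxy-2-(methoxymethoxy)-6-[2-(trimethylsilyl)-1,3-dithian-2-yl]benzoate | COCOc1c(C(=O)OCC=C)c(C2([Si](C)(C)C)SCCCS2)cc(OC)c1CO[Si](C)(C)C(C)(C)C | intermediate
12 | allyl 6-(1,3-dithian-2-yl)-3-(hydroxymethyl)-4-methoxy-2-(methoxymethoxy)benzoate | COCOc1c(C(=O)OCC=C)c(C2SCCCS2)cc(OC)c1CO | intermediate
13 | allyl 6-formyl-3-(hydroxymethyl)-4-methoxy-2-(methoxymethoxy)benzoate | COCOc1c(C(=O)OCC=C)c(C=O)cc(OC)c1CO | intermediate
14 | methyl 2,4-dihydroxy-3,6-dimethylbenzoate | COC(=O)c1c(C)cc(O)c(C)c1O | starting material
15 | methyl 2-hydroxy-4-methoxy-3,6-dimethylbenzoate | COC(=O)c1c(C)cc(OC)c(C)c1O | intermediate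
16 | 2-hydroxy-4-methoxy-3,6-dimethylbenzoic acid | Cc1cc(OC)c(C)c(O)c1C(=O)O | intermediate
17 | allyl 6-formyl-3-[(2-hydroxy-4-methoxy-3,6-dimethylbenzoyl)oxymethyl]-4-methoxy-2-(methoxymethoxy)benzoate | COCOc1c(C(=O)OCC=C)c(C=O)cc(OC)c1COC(=O)c1c(C)cc(OC)c(C)c1O | intermediate
18 | allyl 2-formyl-6-hydroxy-5-[(2-hydroxy-4-methoxy-3,6-dimethylbenzoyl)oxymethyl]-4-methoxybenzoate | COc1cc(C)c(C(=O)OCc2c(OC)cc(C=O)c(C(=O)OCC=C)c2O)c(O)c1C | intermediate
19 | racemic [3,7-dihydroxy-5-methoxy-1-oxo-1,3-dihydroisobenzofuran-6-yl]methyl 2-hydroxy-4-methoxy-3,6-dimethylbenzoate (both configurations at C3) | COc1cc(C)c(C(=O)OCc2c(OC)cc3c(c2O)C(=O)OC3O)c(O)c1C | intermediate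
20 | [(3R)-3,7-dihydroxy-5-methoxy-1-oxo-1,3-dihydroisobenzofuran-6-yl]methyl 2-hydroxy-4-methoxy-3,6-dimethylbenzoate | COc1cc(C)c(C(=O)OCc2c(OC)cc3c(c2O)C(=O)O[C@H]3O)c(O)c1C | target

## Step count and least certain steps

Total step count: 13. Longest linear sequence: 11 steps (steps 1 to 7 and 10 to 13, from 1). The ring A branch (steps 8 and 9) joins at step 10.

Step 13. The most likely failure is crystallisation of 19 as a racemic compound and not as a conglomerate, so that dissolution and regrowth cannot enrich one hand; ring–chain equilibration that is too slow in the chosen medium would have the same effect. The fallback uses known chemistry and runs from 19 to 20: preparative chromatography on an immobilised polysaccharide chiral stationary phase with an aprotic eluent at low temperature, cold evaporation of the (3R) fraction and storage as a solid. The (3S) fraction is re-equilibrated with a trace of Et3N and recycled. No new compound is made (F0).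

Step 4 (key step). The most likely failure is loss of aryllithium 9 before carboxylation. This could happen by proton transfer from 2,2,6,6-tetramethylpiperidine during the warm period, by addition of the amide base to 8 in competition with the hindered carbanion, or by migration of SiMe3 from the dithiane carbon to C7a. The fallback runs from 5 back to 10 and separates the two bond formations. The aryne is generated and trapped by lithiated 6 as in step 4 but quenched with methanol, which gives tert-butyl({6-methoxy-2-(methoxymethoxy)-4-[2-(trimethylsilyl)-1,3-dithian-2-yl]phenyl}methoxy)dimethylsilane F1. The methoxymethoxy group then directs n-BuLi/TMEDA (THF, −78 °C, no amine present) to C7a, the only free position ortho to it, and immediate introduction of CO2 gives 10.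

Step 6. The most likely failure is incomplete cleavage of the C–Si bond, or attack of the fluoride-generated carbanion or of hydroxide on the allyl ester. The fallback runs from 10 back to 12 and removes silicon before the ester is made. TBAF acts on the tetrabutylammonium carboxylate of 10, which is inert to nucleophiles, and gives 6-(1,3-dithian-2-yl)-3-(hydroxymethyl)-4-methoxy-2-(methoxymethoxy)benzoic acid F2. Allyl bromide with KHCO3 in DMF then alkylates the carboxylate but not the alcohol and gives 12.

Step 10. The most likely failure is ionisation of the alkoxyphosphonium ion at a benzylic carbon flanked by two oxygens, leading to N-alkylation of the hydrazide and oligomers, or competing O-alkylation of the phenol of 16. The fallback runs from 12 and 16 back to 17 and forms the acyl–oxygen bond instead of the alkyl–oxygen bond. 16 is condensed with acetone (trifluoroacetic anhydride, CF3CO2H) to 7-methoxy-2,2,5,8-tetramethyl-4H-1,3-benzodioxin-4-one F3. The sodium alkoxide of 12 (NaH, THF, 0 °C; the dithiane stage is used because an alkoxide would not tolerate the aldehyde of 13) opens F3 with loss of acetone to allyl 6-(1,3-dithian-2-yl)-3-[(2-hydroxy-4-methoxy-3,6-dimethylbenzoyl)oxymethyl]-4-methoxy-2-(methoxymethoxy)benzoate F4. MeI/CaCO3 in aqueous MeCN then unmasks the aldehyde and gives 17.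

Step 11. The most likely failure is acid-induced ionisation of the benzylic C–O bond of the ortho-oxygenated benzyl ester (loss of 16 towards an ortho-quinone methide) in competition with acetal hydrolysis. The fallback runs from 10 back to 19 and is a protecting-group relay that leaves no acid-labile group once the depside ester exists.
- MgBr2·OEt2 (Et2O/CH2Cl2, rt) removes the methoxymethyl group of 10 by chelation between carboxylate and acetal oxygens and gives 3-{[tert-butyl(dimethyl)silyl]oxymethyl}-2-hydroxy-4-methoxy-6-[2-(trimethylsilyl)-1,3-dithian-2-yl]benzoic acid F5.
- Allyl bromide/K2CO3 (DMF, 50 °C) alkylates carboxylate and phenol together and gives allyl 2-(allyloxy)-3-{[tert-butyl(dimethyl)silyl]oxymethyl}-4-methoxy-6-[2-(trimethylsilyl)-1,3-dithian-2-yl]benzoate F6.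
- TBAF gives allyl 2-(allyloxy)-6-(1,3-dithian-2-yl)-3-(hydroxymethyl)-4-methoxybenzoate F7.
- MeI/CaCO3 gives allyl 2-(allyloxy)-6-formyl-3-(hydroxymethyl)-4-methoxybenzoate F8.
- Mitsunobu esterification with 16 gives allyl 2-(allyloxy)-6-formyl-3-[(2-hydroxy-4-methoxy-3,6-dimethylbenzoyl)oxymethyl]-4-methoxybenzoate F9.
- Pd(PPh3)4 with TolSO2Na removes the allyl ether and the allyl ester together and gives 19 directly, in the same number of steps as the main line.

## Further compounds

F0 | step 13 | none | none
F1 | step 4 | tert-butyl({6-methoxy-2-(methoxymethoxy)-4-[2-(trimethylsilyl)-1,3-dithian-2-yl]phenyl}methoxy)dimethylsilane | COCOc1cc(C2([Si](C)(C)C)SCCCS2)cc(OC)c1CO[Si](C)(C)C(C)(C)C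
F2 | step 6 | 6-(1,3-dithian-2-yl)-3-(hydroxymethyl)-4-methoxy-2-(methoxymethoxy)benzoic acid | COCOc1c(C(=O)O)c(C2SCCCS2)cc(OC)c1CO
F3 | step 10 | 7-methoxy-2,2,5,8-tetramethyl-4H-1,3-benzodioxin-4-one | COc1cc(C)c2c(c1C)OC(C)(C)OC2=O
F4 | step 10 | allyl 6-(1,3-dithian-2-yl)-3-[(2-hydroxy-4-methoxy-3,6-dimethylbenzoyl)oxymethyl]-4-methoxy-2-(methoxymethoxy)benzoate | COCOc1c(C(=O)OCC=C)c(C2SCCCS2)cc(OC)c1COC(=O)c1c(C)cc(OC)c(C)c1O
F5 | step 11 | 3-{[tert-butyl(dimethyl)silyl]oxymethyl}-2-hydroxy-4-methoxy-6-[2-(trimethylsilyl)-1,3-dithian-2-yl]benzoic acid | COc1cc(C2([Si](C)(C)C)SCCCS2)c(C(=O)O)c(O)c1CO[Si](C)(C)C(C)(C)C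
F6 | step 11 | allyl 2-(allyloxy)-3-{[tert-butyl(dimethyl)silyl]oxymethyl}-4-methoxy-6-[2-(trimethylsilyl)-1,3-dithian-2-yl]benzoate | COc1cc(C2([Si](C)(C)C)SCCCS2)c(C(=O)OCC=C)c(OCC=C)c1CO[Si](C)(C)C(C)(C)C
F7 | step 11 | allyl 2-(allyloxy)-6-(1,3-dithian-2-yl)-3-(hydroxymethyl)-4-methoxybenzoate | COc1cc(C2SCCCS2)c(C(=O)OCC=C)c(OCC=C)c1CO
F8 | step 11 | allyl 2-(allyloxy)-6-formyl-3-(hydroxymethyl)-4-methoxybenzoate | COc1cc(C=O)c(C(=O)OCC=C)c(OCC=C)c1CO
F9 | step 11 | allyl 2-(allyloxy)-6-formyl-3-[(2-hydroxy-4-methoxy-3,6-dimethylbenzoyl)oxymethyl]-4-methoxybenzoate | COc1cc(C)c(C(=O)OCc2c(OC)cc(C=O)c(C(=O)OCC=C)c2OCC=C)c(O)c1C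
A1 | alternative 1 | 6-(5,5-dimethoxy-2,4-dioxopentyl)-2,2-dimethyl-4H-1,3-dioxin-4-one | COC(OC)C(=O)CC(=O)CC1=CC(=O)OC(C)(C)O1
A2 | alternative 1 | 5-(dimethoxymethyl)-7-hydroxy-2,2-dimethyl-4H-1,3-benzodioxin-4-one | COC(OC)c1cc(O)cc2c1C(=O)OC(C)(C)O2
A3 | alternative 2 | 2,4-dimethoxy-3-methylbenzoic acid | COc1ccc(C(=O)O)c(OC)c1C
A4 | alternative 2 | 5,7-dimethoxy-6-methylisobenzofuran-1(3H)-one | COc1cc2c(c(OC)c1C)C(=O)OC2
A5 | alternative 3 | allyl 2-formyl-6-hydroxy-4-methoxybenzoate | COc1cc(C=O)c(C(=O)OCC=C)c(O)c1
A6 | alternative 3 | allyl 2-formyl-6-hydroxy-5-[(2-hydroxy-4-methoxy-3,6-dimethylbenzoyl)oxymethyl]-4-methoxybenzoate | COc1cc(C)c(C(=O)OCc2c(OC)cc(C=O)c(C(=O)OCC=C)c2O)c(O)c1C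
A7 | alternative 3 | allyl 7-formyl-5-methoxy-2-phenyl-4H-1,3,2-benzodioxaborine-8-carboxylate | COc1cc(C=O)c(C(=O)OCC=C)c2OB(c3ccccc3)OCc12
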